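- Of the constants these runs offer, I use one ratio of rates, read at the stall, and it chooses my next charge.

| flask | starting material | reagent | second substrate | free catalyst | temperature | remark | time |
|---|---|---|---|---|---|---|---|
| cedar | 0.27 M | 0.54 M | 0.26 M | 0.54 mM | 75 °C | run made earlier |  |
| oak | 0.27 M | 0.54 M | 0.32 M | 0.54 mM | 100 °C | run made earlier |  |
| elm | 0.27 M | 0.54 M | 0.56 M | 0.54 mM | 75 °C | run made earlier |  |
| birch | 0.21 M | 0.54 M | 0.54 M | 0.54 mM | 100 °C | run made earlier |  |
| west | 0.20 M | 0.800 M | 0.540 M | 0.54 mM | 100 °C |  | 30 min |
| east | 0.27 M | 1.50 M | 0.540 M | 0.54 mM | 80 °C |  | 30 min |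
| north | 0.15 M | 0.540 M | 0.200 M | 0.54 mM | 85 °C |  | 30 min |
| north-west | 0.50 M | 0.540 M | 0.200 M | 0.54 mM | 100 °C |  | 30 min |
| south-west | 0.27 M | 0.150 M | 0.540 M | 0.54 mM | 120 °C |  | 30 min |
| south | 0.27 M | 0.540 M | 0.540 M | 0.54 mM | 100 °C |  | 30 min |

| run | time / min | target / % | starting material / % |
|---|---|---|---|
| cedar | 5.00 | 68 | 33 |
| cedar | 8.00 | 74 | 21 |
| cedar | 15.0 | 84 | 15 |
| cedar | 30.0 | 90 | 14 |
| cedar | 50.0 | 93 | 7 |
| oak | 3.00 | 74 | 26 |
| oak | 6.00 | 77 | 17 |
| oak | 10.0 | 84 | 18 |
| oak | 12.0 | 81 | 13 |
| oak | 15.0 | 73 | 13 |
| elm | 5.00 | 64 | 31 |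
| elm | 15.0 | 80 | 22 |
| elm | 30.0 | 81 | 15 |
| elm | 50.0 | 86 | 17 |
| birch | 1.33 | 64 | 36 |
| birch | 4.00 | 77 | 18 |
| birch | 8.00 | 80 | 11 |
| birch | 10.0 | 78 | 13 |
| birch | 15.0 | 80 | 10 |

(readings scatter by 2 percentage points)

1. the flasks by amount of target, in percent of the starting material charged, highest first, at 30 min (west / east / north / north-west / south-west / south)
2. the same order at 6.0 min (west / east / north / north-west / south-west / south)
3. the amount of target, in percent of the starting material charged of the flask you put first, at 30 min
4. the amount of target, in percent of the starting material charged of the flask you put last, at 30 min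

- a reading or a percentage of target counts all its forms, free or not

- Suppose starting material falls, per unit of itself, at a rate set by free catalyst and reagent, while free catalyst dies at its own first-order rate.
- Dividing the one rate by the other removes time, so the fraction of the charge left at the stall is the exponential of minus a pure number.
- Birch looks stalled: starting material reads 11%, 13% and 10% of its charge from 8.00 min on, each good to 2 percentage points.
- Its last reading gives 2.30, which I call the stall number, the logarithm of charge over residue.
- Cedar, at 75 °C, reads 7% at 50.0 min, a stall number of 2.66, larger than birch's, though within the scatter. But cedar differs from birch in starting material and second substrate as well, so I read this as: the cooler run shows no lower stall number.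
- Oak, at 100 °C, reads target falling from 84% at 10.0 min to 73% at 15.0 min, while cedar is still at 93% at its last reading. So I keep the flask cool.
- Reagent was never varied. My assumption is a pseudo-first-order picture, with the stall number scaling with the reagent charge, taken from birch and ignoring temperature.
- West then has 3.41, a residue of 3.30%.
- East has 6.40, a residue of 0.167%.
- South-west has 0.640, a residue of 52.7%.
- So I would charge reagent heavily and run cool, as east does, and I expect south-west last, its reagent charge being the lowest.
- The forecast also puts east first, “cooler with excess second substrate”, but it puts north-west last: east > north > west > south > south-west > north-west at 30 min and west > south > east > north > south-west > north-west at 6.0 min, with 87% on top and 32% at the bottom.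

    second substrate + reagent + free catalyst → free catalyst + second product (k = 835 M⁻² min⁻¹, Ea = 48.0 kJ mol⁻¹)
    free catalyst → spent catalyst (k = 0.197 min⁻¹, Ea = 96.0 kJ mol⁻¹)
    starting material + reagent + free catalyst → free catalyst + target (k = 4760 M⁻² min⁻¹, Ea = 44.0 kJ mol⁻¹)
    reagent + target → over-reaction product (k = 0.299 M⁻¹ min⁻¹, Ea = 63.0 kJ mol⁻¹)
    reagent + target ⇌ idle adduct, settled at all times (K = 24.2 M⁻¹, ΔH = −60.0 kJ mol⁻¹)
    (constants at 100 °C)

- The flasks give east > north > west > south > north-west > south-west at 30 min and east > west > north > south > north-west > south-west at 6.0 min, with 96.3% in east and 19.6% in south-west. West keeps 1.9% of its starting material, a stall number of 3.96 against my 3.41. South-west keeps 71% against my 52.7%, and east keeps 0% against my 0.167%. Yet east has not come to rest. Between 30.0 min and 300 min its free catalyst goes from 35.9% to 0%, its over-reaction product climbs from 3.66% to 31.6%, and its target falls to 68.4%.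

The runs are simulated with made-up constants, and the scatter is random.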